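**Retrosynthetic overview**
- Target 29 comes from macrocycle 27 by removal of the sulfonyl and silyl groups. 27 comes from seco hydroxy sulfonamide 26 by forming the N–CH2 bond at the central spermidine nitrogen. This secondary amine between the three-carbon and four-carbon arms is the only basic N, and it sits in the flexible chain, far from both Z-enamides (C=C–C(=O)N) and from the cis-fused hexahydrodibenzofuran.
- 26 comes from C8 aryl boronate 20 and Z-iodoacrylamide 25 by Suzuki coupling with retention. 20 comes from C9b aldehyde 15 by Still–Gennari olefination, hydrolysis, amidation with 4-aminobutan-1-ol and borylation of the C8 chloride.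
- 15 comes from tricycle 10 by allylic oxidation at C3 (cis to the ring oxygen), alkene hydrogenation and protecting-group exchange. 10 comes from aryl ether 9 by intramolecular Heck reaction (quaternary C9b, cis fusion). 9 comes from a palladium-catalysed asymmetric allylic etherification of 2-bromo-4-chlorophenol, which sets C4a.
- Ring order: cyclohexene ring (step 1), dihydrofuran ring (step 6), 20-membered macrocycle (step 19).

Key step: step 19

Assumption (step 3): the route is written for the ligand enantiomer that delivers the phenoxide so as to give the (6R) ether.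

**Step 1**
Reactants: 1 glutaraldehyde (pentanedial, aqueous); 2 trimethyl phosphonoacetate
Product: 4 methyl 6-hydroxycyclohex-1-ene-1-carboxylate (racemic), via hydroxy phosphonate aldehyde 3 (not isolated)
Conditions: K2CO3, H2O, rt
Reagents that add atoms: none
Why: The phosphonate carbanion adds to one formyl group (aldol-type addition) and the adduct closes onto the second formyl group by intramolecular Horner–Wadsworth–Emmons olefination, a known one-pot route from glutaraldehyde to this hydroxy enoate.

**Step 2**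
Reactants: 4 methyl 6-hydroxycyclohex-1-ene-1-carboxylate
Product: 5 methyl 6-{[(2,2,2-trichloroethoxy)carbonyl]oxy}cyclohex-1-ene-1-carboxylate (racemic)
Conditions: Cl3CCH2OCOCl, pyridine, CH2Cl2, 0 °C
Reagents that add atoms: 2,2,2-trichloroethyl chloroformate, ClC(=O)OCC(Cl)(Cl)Cl
Why: O-Acylation of the secondary allylic alcohol gives the allylic carbonate that serves as the leaving group for π-allyl palladium formation.

**Step 3**
Reactants: 5 allylic carbonate; 6 2-bromo-4-chlorophenol
Product: 7 methyl (6R)-6-(2-bromo-4-chlorophenoxy)cyclohex-1-ene-1-carboxylate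
Conditions: [Pd(η3-C3H5)Cl]2 (1 mol%), trans-N,N'-bis[2-(diphenylphosphino)benzoyl]cyclohexane-1,2-diamine (3 mol%, the enantiomer that gives the 6R ether), Et3N, CH2Cl2, rt
Reagents that add atoms: none
Why: In this palladium-catalysed asymmetric allylic alkylation (Tsuji–Trost etherification) both enantiomers of 5 ionise to the same symmetric 2-carbomethoxy π-allyl complex, and the chiral diphosphine directs the phenoxide to one enantiotopic terminus, which sets the C–O stereocentre (the later C4a) by catalyst control, a reaction known for ortho-bromophenols with this type of carbonate.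

**Step 4**
Reactants: 7 aryl ether ester
Product: 8 [(6R)-6-(2-bromo-4-chlorophenoxy)cyclohex-1-en-1-yl]methanol
Conditions: i-Bu2AlH, CH2Cl2, −78 °C; aq. Rochelle salt
Reagents that add atoms: none
Why: 1,2-Hydride reduction of the conjugated ester gives the allylic alcohol without touching the aryl halides or the stereocentre, and removes the electron-withdrawing group that would make the allylic aryl ether prone to ionisation in the Heck step.

**Step 5**
Reactants: 8 allylic alcohol
Product: 9 tert-butyl{[(6R)-6-(2-bromo-4-chlorophenoxy)cyclohex-1-en-1-yl]methoxy}dimethylsilane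
Conditions: TBSCl, imidazole, DMF, rt
Reagents that add atoms: tert-butyldimethylsilyl chloride, CC(C)(C)[Si](C)(C)Cl
Why: Standard silylation masks the primary allylic alcohol, which Ag2CO3 would otherwise oxidise in the next step, as an ether that cannot ionise to a π-allyl complex.

**Step 6**
Reactants: 9 silyl ether
Product: 10 (4aR,9bR)-9b-{[(tert-butyldimethylsilyl)oxy]methyl}-8-chloro-3,4,4a,9b-tetrahydrodibenzo[b,d]furan (cis-fused, C1=C2 alkene)
Conditions: Pd(OAc)2 (15 mol%), dppp (15 mol%), Ag2CO3, toluene, 107 °C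
Reagents that add atoms: none
Why: In this intramolecular Mizoroki–Heck reaction oxidative addition occurs only at C–Br, 5-exo-trig carbopalladation delivers the aryl group to the alkene face held by the C4a–O tether so that quaternary C9b forms with obligatory cis fusion, and β-hydride elimination toward C2 leaves the C1=C2 alkene, while Ag2CO3 with the chelating diphosphine suppresses ionisation of the allylic aryl ether.

**Step 7**
Reactants: 10 tricyclic alkene
Product: 11 (3S,4aR,9bR)-9b-{[(tert-butyldimethylsilyl)oxy]methyl}-8-chloro-3,4,4a,9b-tetrahydrodibenzo[b,d]furan-3-ol (3-OH cis to the ring oxygen)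
Conditions: SeO2, NaH2PO4, quartz sand, 1,4-dioxane, 150 °C (sealed tube)
Reagents that add atoms: selenium dioxide, O=[Se]=O
Why: Selenium dioxide allylic oxidation (ene reaction, then [2,3]-sigmatropic shift) can only use the C3 hydrogens because the other allylic carbon C9b is quaternary; selenium attacks C1 anti to the CH2OTBS group and the suprafacial shift returns oxygen to C3 on the face of the C4a–O bond, the sense known for closely related 9b-substituted tetrahydrodibenzofurans.

**Step 8**
Reactants: 11 allylic alcohol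
Product: 12 (3R,4aR,9bR)-9b-{[(tert-butyldimethylsilyl)oxy]methyl}-8-chloro-1,2,3,4,4a,9b-hexahydrodibenzo[b,d]furan-3-ol
Conditions: H2 (1 atm), [Ir(cod)(PCy3)(py)]PF6 (5 mol%), CH2Cl2, rt
Reagents that add atoms: none
Why: Hydroxyl-directed homogeneous hydrogenation with the cationic iridium catalyst saturates the hindered C1=C2 alkene without touching the aryl chloride or the ethers, and creates no stereocentre.

**Step 9**
Reactants: 12 secondary alcohol
Product: 13 tert-butyl{[(3R,4aR,9bR)-8-chloro-3-[(triisopropylsilyl)oxy]-1,2,3,4,4a,9b-hexahydrodibenzo[b,d]furan-9b-yl]methoxy}dimethylsilane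
Conditions: TIPSOTf, 2,6-lutidine, CH2Cl2, 0 °C
Reagents that add atoms: triisopropylsilyl trifluoromethanesulfonate, CC(C)[Si](OS(=O)(=O)C(F)(F)F)(C(C)C)C(C)C
Why: Silylation with the reactive silyl triflate puts a TIPS ether on C3 that is far more stable to acid than the primary TBS ether, which makes the next selective deprotection possible and blocks C3–OH in the key step.

**Step 10**
Reactants: 13 bis-silyl ether
Product: 14 {(3R,4aR,9bR)-8-chloro-3-[(triisopropylsilyl)oxy]-1,2,3,4,4a,9b-hexahydrodibenzo[b,d]furan-9b-yl}methanol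
Conditions: camphorsulfonic acid (cat.), MeOH/CH2Cl2, 0 °C to rt
Reagents that add atoms: none
Why: Acid-catalysed methanolysis cleaves the more labile primary TBS ether while the secondary TIPS ether survives, following the established order of silyl ether lability.

**Step 11**
Reactants: 14 primary alcohol
Product: 15 (3R,4aR,9bS)-8-chloro-3-[(triisopropylsilyl)oxy]-1,2,3,4,4a,9b-hexahydrodibenzo[b,d]furan-9b-carbaldehyde
Conditions: Dess–Martin periodinane, CH2Cl2, rt
Reagents that add atoms: none
Why: Dess–Martin oxidation converts the neopentyl-type alcohol to the aldehyde under neutral conditions, and the aldehyde has no α-hydrogen, so it can neither epimerise nor eliminate the β-aryloxy group.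

**Step 12**
Reactants: 15 aldehyde
Product: 16 methyl (2Z)-3-{(3R,4aR,9bS)-8-chloro-3-[(triisopropylsilyl)oxy]-1,2,3,4,4a,9b-hexahydrodibenzo[b,d]furan-9b-yl}prop-2-enoate
Conditions: (CF3CH2O)2P(O)CH2CO2Me, KN(SiMe3)2, 18-crown-6, THF, −78 °C
Reagents that add atoms: methyl bis(2,2,2-trifluoroethyl)phosphonoacetate, COC(=O)CP(=O)(OCC(F)(F)F)OCC(F)(F)F
Why: In the Still–Gennari variant of the Horner–Wadsworth–Emmons reaction the electron-poor phosphonate with a dissociated potassium counter-ion eliminates fast from the kinetically formed adduct and should give the Z-enoate, and the non-enolisable aldehyde tolerates the base.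

**Step 13**
Reactants: 16 Z-enoate
Product: 17 (2Z)-3-{(3R,4aR,9bS)-8-chloro-3-[(triisopropylsilyl)oxy]-1,2,3,4,4a,9b-hexahydrodibenzo[b,d]furan-9b-yl}prop-2-enoic acid
Conditions: LiOH, THF/MeOH/H2O, rt; then 1 M HCl to pH 4
Reagents that add atoms: lithium hydroxide, [Li+].[OH-]
Why: Saponification of the methyl ester; the β-carbon is shielded by the quaternary centre, so conjugate addition and Z to E isomerisation are not expected, and the TIPS ether is stable to aqueous base.

**Step 14**
Reactants: 17 Z-acid; 18 4-aminobutan-1-ol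
Product: 19 (2Z)-3-{(3R,4aR,9bS)-8-chloro-3-[(triisopropylsilyl)oxy]-1,2,3,4,4a,9b-hexahydrodibenzo[b,d]furan-9b-yl}-N-(4-hydroxybutyl)prop-2-enamide
Conditions: DIC, HOBt, CH2Cl2/DMF, 0 °C to rt
Reagents that add atoms: none
Why: Carbodiimide/HOBt amide coupling is chemoselective for the far more nucleophilic amino group, so the primary alcohol needed for the key step is brought in unprotected.

**Step 15**
Reactants: 19 aryl chloride
Product: 20 (2Z)-N-(4-hydroxybutyl)-3-{(3R,4aR,9bS)-8-(4,4,5,5-tetramethyl-1,3,2-dioxaborolan-2-yl)-3-[(triisopropylsilyl)oxy]-1,2,3,4,4a,9b-hexahydrodibenzo[b,d]furan-9b-yl}prop-2-enamide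
Conditions: Pd2(dba)3 (2 mol%), XPhos (8 mol%), B2pin2, KOAc, 1,4-dioxane, 100 °C
Reagents that add atoms: bis(pinacolato)diboron, CC1(C)OB(OC1(C)C)B1OC(C)(C)C(C)(C)O1
Why: Miyaura borylation of the electron-rich aryl chloride with a bulky biarylphosphine palladium catalyst and the weak base KOAc tolerates the free alcohol, the secondary amide and the hindered Z-enamide.

**Step 16**
Reactants: 21 propane-1,3-diamine (6 equiv); 22 2-nitrobenzenesulfonyl chloride
Product: 23 N-(3-aminopropyl)-2-nitrobenzenesulfonamide
Conditions: CH2Cl2, 0 °C, slow addition of 22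
Reagents that add atoms: none
Why: Sulfonylation of one amino group; the large excess of diamine makes mono-sulfonylation dominant and binds the HCl.

**Step 17**
Reactants: 24 (Z)-3-iodoacrylic acid; 23 N-(3-aminopropyl)-2-nitrobenzenesulfonamide
Product: 25 (2Z)-3-iodo-N-(3-{[(2-nitrophenyl)sulfonyl]amino}propyl)prop-2-enamide
Conditions: DIC, HOBt, CH2Cl2, 0 °C
Reagents that add atoms: none
Why: Carbodiimide/HOBt amide coupling at low temperature acylates the primary amine (the sulfonamide N–H is not nucleophilic) faster than the amine can add to the β-iodo enoate, and the Z-configured C=C–I unit is retained.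

**Step 18**
Reactants: 20 aryl boronate; 25 Z-iodoacrylamide
Product: 26 seco hydroxy sulfonamide, (2Z)-N-(4-hydroxybutyl)-3-{(3R,4aR,9bS)-8-[(1Z)-3-oxo-3-({3-[(2-nitrophenyl)sulfonylamino]propyl}amino)prop-1-en-1-yl]-3-[(triisopropylsilyl)oxy]-1,2,3,4,4a,9b-hexahydrodibenzo[b,d]furan-9b-yl}prop-2-enamide
Conditions: Pd[P(o-tol)3]2 (5 mol%), K3PO4, THF/H2O, 40 °C, exclusion of light
Reagents that add atoms: none
Why: Suzuki–Miyaura coupling of an aryl boronate with a Z-alkenyl iodide proceeds with retention of alkene geometry, and the bulky tri-o-tolylphosphine ligand is chosen because it is known to suppress Z to E isomerisation with Z-β-halo acrylic acid derivatives.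

**Step 19**
Reactants: 26 seco hydroxy sulfonamide
Product: 27 N-(2-nitrophenylsulfonyl), O-triisopropylsilyl macrocycle (20-membered ring; Z,Z; 3R,4aR,9bS)
Conditions: PPh3, DIAD, THF/toluene (about 2 mM), slow addition of 26, rt
Reagents that add atoms: none
Why: PPh3 and DIAD form a betaine that is protonated by the sulfonamide N–H and converts the primary alcohol into its alkoxyphosphonium ion; the sulfonamide anion then displaces Ph3P=O at the CH2 carbon by intramolecular SN2 attack, which is the Fukuyama–Mitsunobu N-alkylation of a 2-nitrobenzenesulfonamide, known also for closing polyamine macrolactams. The 20-membered ring closes in a 20-exo-tet mode at a bond inside the flexible spermidine chain, so little strain should build up, while the tricycle and the two Z-enamides act as a preorganising turn. No stereocentre is formed, and the three existing centres and both Z-alkenes see only neutral conditions at room temperature. The step needs chemoselectivity for the sulfonamide nitrogen and for ring closure over oligomerisation: the two amide N–H groups are too weakly acidic to enter the Mitsunobu cycle (so the hydroxybutyl amide should not close to a pyrrolidine), C3–OH is blocked as its TIPS ether, and slow addition at high dilution favours the intramolecular path. The sulfonyl group also keeps the nitrogen from adding to the enamides.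

**Step 20**
Reactants: 27 N-sulfonyl macrocycle
Product: 28 O-triisopropylsilyl macrocyclic secondary amine (Z,Z; 3R,4aR,9bS)
Conditions: PhSH, K2CO3, DMF, rt
Reagents that add atoms: none
Why: In the Fukuyama deprotection thiophenolate adds to the nitro-activated ring at the sulfonyl-bearing carbon (Meisenheimer complex) and loss of SO2 releases the secondary amine; the β-substituted Z-enamides are poor thiol acceptors at room temperature, so the reaction is stopped as soon as 27 is consumed.

**Step 21**
Reactants: 28 O-silyl macrocyclic amine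
Product: 29 target, CNP0243477.1
Conditions: HF·pyridine, THF, 0 °C to rt; aq. NaHCO3
Reagents that add atoms: none
Why: Fluoride cleaves the Si–O bond of the TIPS ether under acidic conditions in which the secondary amine is protonated and cannot add to the enamides, leaving the three stereocentres and both Z-alkenes untouched.

**Compound list**
1 | glutaraldehyde (pentanedial) | O=CCCCC=O | starting material
2 | trimethyl phosphonoacetate | COC(=O)CP(=O)(OC)OC | starting material
3 | methyl 2-(dimethoxyphosphoryl)-3-hydroxy-7-oxoheptanoate (open-chain adduct, not isolated) | COC(=O)C(P(=O)(OC)OC)C(O)CCCC=O | intermediate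
4 | methyl 6-hydroxycyclohex-1-ene-1-carboxylate (racemic) | COC(=O)C1=CCCCC1O | intermediate
5 | methyl 6-{[(2,2,2-trichloroethoxy)carbonyl]oxy}cyclohex-1-ene-1-carboxylate (racemic) | COC(=O)C1=CCCCC1OC(=O)OCC(Cl)(Cl)Cl | intermediate
6 | 2-bromo-4-chlorophenol | Oc1ccc(Cl)cc1Br | starting material
7 | methyl (6R)-6-(2-bromo-4-chlorophenoxy)cyclohex-1-ene-1-carboxylate | COC(=O)C1=CCCC[C@H]1Oc1ccc(Cl)cc1Br | intermediate
8 | [(6R)-6-(2-bromo-4-chlorophenoxy)cyclohex-1-en-1-yl]methanol | OCC1=CCCC[C@H]1Oc1ccc(Cl)cc1Br | intermediate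
9 | tert-butyl{[(6R)-6-(2-bromo-4-chlorophenoxy)cyclohex-1-en-1-yl]methoxy}dimethylsilane | CC(C)(C)[Si](C)(C)OCC1=CCCC[C@H]1Oc1ccc(Cl)cc1Br | intermediate
10 | (4aR,9bR)-9b-{[(tert-butyldimethylsilyl)oxy]methyl}-8-chloro-3,4,4a,9b-tetrahydrodibenzo[b,d]furan | CC(C)(C)[Si](C)(C)OC[C@]12C=CCC[C@H]1Oc1ccc(Cl)cc12 | intermediate
11 | (3S,4aR,9bR)-9b-{[(tert-butyldimethylsilyl)oxy]methyl}-8-chloro-3,4,4a,9b-tetrahydrodibenzo[b,d]furan-3-ol | CC(C)(C)[Si](C)(C)OC[C@]12C=C[C@@H](O)C[C@H]1Oc1ccc(Cl)cc12 | intermediate
12 | (3R,4aR,9bR)-9b-{[(tert-butyldimethylsilyl)oxy]methyl}-8-chloro-1,2,3,4,4a,9b-hexahydrodibenzo[b,d]furan-3-ol | CC(C)(C)[Si](C)(C)OC[C@]12CC[C@@H](O)C[C@H]1Oc1ccc(Cl)cc12 | intermediate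
13 | tert-butyl{[(3R,4aR,9bR)-8-chloro-3-[(triisopropylsilyl)oxy]-1,2,3,4,4a,9b-hexahydrodibenzo[b,d]furan-9b-yl]methoxy}dimethylsilane | CC(C)(C)[Si](C)(C)OC[C@]12CC[C@@H](O[Si](C(C)C)(C(C)C)C(C)C)C[C@H]1Oc1ccc(Cl)cc12 | intermediate
14 | {(3R,4aR,9bR)-8-chloro-3-[(triisopropylsilyl)oxy]-1,2,3,4,4a,9b-hexahydrodibenzo[b,d]furan-9b-yl}methanol | OC[C@]12CC[C@@H](O[Si](C(C)C)(C(C)C)C(C)C)C[C@H]1Oc1ccc(Cl)cc12 | intermediate
15 | (3R,4aR,9bS)-8-chloro-3-[(triisopropylsilyl)oxy]-1,2,3,4,4a,9b-hexahydrodibenzo[b,d]furan-9b-carbaldehyde | O=C[C@]12CC[C@@H](O[Si](C(C)C)(C(C)C)C(C)C)C[C@H]1Oc1ccc(Cl)cc12 | intermediate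
16 | methyl (2Z)-3-{(3R,4aR,9bS)-8-chloro-3-[(triisopropylsilyl)oxy]-1,2,3,4,4a,9b-hexahydrodibenzo[b,d]furan-9b-yl}prop-2-enoate | COC(=O)/C=C\[C@]12CC[C@@H](O[Si](C(C)C)(C(C)C)C(C)C)C[C@H]1Oc1ccc(Cl)cc12 | intermediate
17 | (2Z)-3-{(3R,4aR,9bS)-8-chloro-3-[(triisopropylsilyl)oxy]-1,2,3,4,4a,9b-hexahydrodibenzo[b,d]furan-9b-yl}prop-2-enoic acid | OC(=O)/C=C\[C@]12CC[C@@H](O[Si](C(C)C)(C(C)C)C(C)C)C[C@H]1Oc1ccc(Cl)cc12 | intermediate
18 | 4-aminobutan-1-ol | NCCCCO | starting material
19 | (2Z)-3-{(3R,4aR,9bS)-8-chloro-3-[(triisopropylsilyl)oxy]-1,2,3,4,4a,9b-hexahydrodibenzo[b,d]furan-9b-yl}-N-(4-hydroxybutyl)prop-2-enamide | OCCCCNC(=O)/C=C\[C@]12CC[C@@H](O[Si](C(C)C)(C(C)C)C(C)C)C[C@H]1Oc1ccc(Cl)cc12 | intermediate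
20 | (2Z)-N-(4-hydroxybutyl)-3-{(3R,4aR,9bS)-8-(4,4,5,5-tetramethyl-1,3,2-dioxaborolan-2-yl)-3-[(triisopropylsilyl)oxy]-1,2,3,4,4a,9b-hexahydrodibenzo[b,d]furan-9b-yl}prop-2-enamide | OCCCCNC(=O)/C=C\[C@]12CC[C@@H](O[Si](C(C)C)(C(C)C)C(C)C)C[C@H]1Oc1ccc(B3OC(C)(C)C(C)(C)O3)cc12 | intermediate
21 | propane-1,3-diamine | NCCCN | starting material
22 | 2-nitrobenzenesulfonyl chloride | O=S(=O)(Cl)c1ccccc1[N+](=O)[O-] | starting material
23 | N-(3-aminopropyl)-2-nitrobenzenesulfonamide | NCCCNS(=O)(=O)c1ccccc1[N+](=O)[O-] | intermediate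
24 | (Z)-3-iodoacrylic acid | OC(=O)/C=C\I | starting material
25 | (2Z)-3-iodo-N-(3-{[(2-nitrophenyl)sulfonyl]amino}propyl)prop-2-enamide | I/C=C\C(=O)NCCCNS(=O)(=O)c1ccccc1[N+](=O)[O-] | intermediate
26 | seco hydroxy sulfonamide with both Z-enamides (3R,4aR,9bS; C3–OTIPS; 4-hydroxybutyl amide on the C9b arm, sulfonamidopropyl amide on the C8 arm) | OCCCCNC(=O)/C=C\[C@]12CC[C@@H](O[Si](C(C)C)(C(C)C)C(C)C)C[C@H]1Oc1ccc(/C=C\C(=O)NCCCNS(=O)(=O)c3ccccc3[N+](=O)[O-])cc12 | intermediate
27 | N-(2-nitrophenylsulfonyl), O-triisopropylsilyl 20-membered macrocycle (Z,Z; 3R,4aR,9bS) | O=C1/C=C\[C@]23CC[C@@H](O[Si](C(C)C)(C(C)C)C(C)C)C[C@H]2Oc2ccc(cc23)/C=C\C(=O)NCCCN(S(=O)(=O)c4ccccc4[N+](=O)[O-])CCCCN1 | intermediate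
28 | O-triisopropylsilyl macrocyclic secondary amine (Z,Z; 3R,4aR,9bS) | O=C1/C=C\[C@]23CC[C@@H](O[Si](C(C)C)(C(C)C)C(C)C)C[C@H]2Oc2ccc(cc23)/C=C\C(=O)NCCCNCCCCN1 | intermediate
29 | CNP0243477.1 (Z,Z macrocyclic spermidine bis-lactam on a (3R,4aR,9bS)-3-hydroxy-hexahydrodibenzofuran) | O=C1/C=C\[C@]23CC[C@@H](O)C[C@H]2Oc2ccc(cc23)/C=C\C(=O)NCCCNCCCCN1 | target

**Step count**
Total: 21 steps. Longest linear sequence: 19 steps (steps 1–15 and 18–21); steps 16–17 make the side-chain fragment 25.

**Steps most likely to fail**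

Step 19 (macrocyclisation). Intermolecular N-alkylation may overtake ring closure and give oligomers, or the activated alcohol may be consumed by elimination or by attack of the neighbouring amide oxygen before the sulfonamide anion reaches it. The fallback closes the same N–CH2 bond in two stages. Starting from 26, Appel conditions (I2, PPh3, imidazole, CH2Cl2, 0 °C) convert the alcohol into the primary iodide F1. F1 is then cyclised with Cs2CO3 in MeCN at high dilution and 50 °C (base-mediated alkylation of the 2-nitrobenzenesulfonamide anion), which rejoins the route at 27.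

Step 7 (allylic oxidation). Over-oxidation to the enone, thermal cleavage of the silyl ether at 150 °C, or insufficient facial selectivity at C3 may occur. In the fallback, 10 is oxidised deliberately to the ketone with CrO3 and 3,5-dimethylpyrazole (CH2Cl2, −20 °C), giving the enone F2. F2 is reduced with LiBH(s-Bu)3 in THF at −78 °C; the bulky hydride should attack the carbonyl from the face opposite the C4a–O bond, a known 1,2-reduction of such β-aryloxy cyclohexenones, and this gives 11. F2 is kept cold and free of base, because a β-aryloxy enone can open by retro-oxa-Michael reaction to an achiral dienone and so racemise.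

Step 12 (Z-olefination). Addition to the hindered neopentyl-type aldehyde may be slow, and Z selectivity may erode at the higher temperature then needed. In the fallback, 15 is converted by Stork–Zhao olefination (Ph3P+CH2I I−, NaN(SiMe3)2, THF/DMPU, −78 °C) into the Z-vinyl iodide F3. Aminocarbonylation of F3 with zerovalent palladium (Pd(PPh3)4, CO (1 atm), 18, Et3N, DMF, 50 °C) forms the Z-enamide with retention and rejoins the route at 19, bypassing 16 and 17; the aryl chloride should not react under these conditions.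

**Further compounds**
F1 | step 19 | (2Z)-N-(4-iodobutyl)-3-{(3R,4aR,9bS)-8-[(1Z)-3-oxo-3-({3-[(2-nitrophenyl)sulfonylamino]propyl}amino)prop-1-en-1-yl]-3-[(triisopropylsilyl)oxy]-1,2,3,4,4a,9b-hexahydrodibenzo[b,d]furan-9b-yl}prop-2-enamide | ICCCCNC(=O)/C=C\[C@]12CC[C@@H](O[Si](C(C)C)(C(C)C)C(C)C)C[C@H]1Oc1ccc(/C=C\C(=O)NCCCNS(=O)(=O)c3ccccc3[N+](=O)[O-])cc12
F2 | step 7 | (4aR,9bR)-9b-{[(tert-butyldimethylsilyl)oxy]methyl}-8-chloro-4,4a-dihydrodibenzo[b,d]furan-3(9bH)-one | CC(C)(C)[Si](C)(C)OC[C@]12C=CC(=O)C[C@H]1Oc1ccc(Cl)cc12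
F3 | step 12 | (3R,4aR,9bS)-8-chloro-9b-[(Z)-2-iodoethenyl]-3-[(triisopropylsilyl)oxy]-1,2,3,4,4a,9b-hexahydrodibenzo[b,d]furan | I/C=C\[C@]12CC[C@@H](O[Si](C(C)C)(C(C)C)C(C)C)C[C@H]1Oc1ccc(Cl)cc12
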